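**Retrosynthetic overview**

1. The target should come from triene 34 by acetylation, desilylation and MnO2 oxidation. Triene 34 should come from an E-selective Wittig reaction of lactol 27. The lactol is a reduced butenolide, a temporary ring that holds the Z-trisubstituted alkene of the side chain and is joined to the cyclopentanone α-carbon by Michael addition.
2. Numbering the core as spiro[4.5]decane (C1–C4 cyclopentane, C5 spiro atom, C6–C10 cyclohexane), the C1 carbinol carbon, C5 and the C6 tertiary carbinol carbon form a 1,3-diol across the spiro atom (an aldol retron once C1 is a ketone), and C10 on the other side of C5 carries a three-carbon chain. This array is what makes the key step possible.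
3. Key disconnection: the C5–C6 bond (aldol addition, closes the cyclohexane and creates the spiro atom) together with the C10–CH2 bond (the allyl group is returned to C1 by a retro-[3,3] shift). This leads to the monocyclic (S)-1-allyl-2-alkylidenecyclopentanol 15 with a single stereocentre.
4. 15 comes from cyclopentanone and the tetrasubstituted enal 8 (aldol condensation, then catalytic enantioselective allylation). 8 comes from δ-hexalactone through a stereodefined enol triflate and cuprate coupling.
5. Ring order: cyclopentane (bought), then cyclohexane (step 11). Temporary rings: δ-lactone (steps 1–4) and butenolide (steps 12–17, opened in step 21).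

Key step: step 11

Remark 1: racemic δ-hexalactone is used; the carbinol carbon it supplies is drawn without descriptor and stays a mixture of both configurations until it is oxidised in step 10.
Remark 2: the (S)-BINOL titanium complex is assumed to give the (S)-carbinol 13; if the first run shows the opposite sense, (R)-BINOL is used and nothing else changes.

**Route**

Step 1
Reactants: 1 rac-6-methyloxan-2-one (δ-hexalactone); 2 methyl 2-[(tert-butyldimethylsilyl)oxy]acetate
Product: 3 3-{2-[(tert-butyldimethylsilyl)oxy]acetyl}-6-methyloxan-2-one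
Conditions: LiN(iPr)2 (2.1 equiv), THF, −78 °C, 1 (2.1 equiv); then 2 (1.0 equiv), −78 → −20 °C; aq. NH4Cl
Reagents that add atoms: none
Why: crossed Claisen condensation in which the lactone lithium enolate is acylated by the more electrophilic α-silyloxy ester and the β-keto lactone is removed from the equilibrium as its enolate; no stereocentre of the target is set here.

Step 2
Reactants: 3 3-{2-[(tert-butyldimethylsilyl)oxy]acetyl}-6-methyloxan-2-one
Product: 4 (1Z)-2-[(tert-butyldimethylsilyl)oxy]-1-(6-methyl-2-oxooxan-3-ylidene)ethyl trifluoromethanesulfonate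
Conditions: NaH, Et2O, 0 °C; then Tf2O, −78 → 0 °C
Reagents that add atoms: trifluoromethanesulfonic anhydride, O=S(=O)(OS(=O)(=O)C(F)(F)F)C(F)(F)F
Why: enol triflate formation from a β-dicarbonyl compound; the sodium enolate is a chelate between the ketone-derived oxygen and the lactone carbonyl, so O-sulfonylation should give the isomer with the triflate oxygen cis to the lactone carbonyl.

Step 3
Reactants: 4 (1Z)-enol triflate
Product: 5 (3E)-3-{1-[(tert-butyldimethylsilyl)oxy]propan-2-ylidene}-6-methyloxan-2-one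
Conditions: Me2CuLi (from MeLi and CuI), Et2O, −78 → −30 °C
Reagents that add atoms: lithium dimethylcuprate, [Li+].C[Cu-]C
Why: cuprate coupling with an enol triflate (addition–elimination at the β-carbon of the unsaturated lactone) replaces the triflate by methyl with retention, which fixes the geometry of the tetrasubstituted alkene of the target (methyl cis to the carbonyl carbon).

Step 4
Reactants: 5 (3E)-3-{1-[(tert-butyldimethylsilyl)oxy]propan-2-ylidene}-6-methyloxan-2-one
Product: 6 (2E)-2-{1-[(tert-butyldimethylsilyl)oxy]propan-2-ylidene}hexane-1,5-diol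
Conditions: iBu2AlH (4 equiv), CH2Cl2, −78 → 0 °C; aq. potassium sodium tartrate
Reagents that add atoms: none
Why: hydride reduction of the α-alkylidene lactone to the diol by 1,2-addition only, which leaves the silyl ether and the alkene geometry untouched.

Step 5
Reactants: 6 (2E)-2-{1-[(tert-butyldimethylsilyl)oxy]propan-2-ylidene}hexane-1,5-diol
Product: 7 (2E)-1-[(tert-butyldimethylsilyl)oxy]-2-methyl-6-[(triethylsilyl)oxy]-3-{[(triethylsilyl)oxy]methyl}hept-2-ene
Conditions: Et3SiCl (2.5 equiv), imidazole, DMF, 0 °C → rt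
Reagents that add atoms: chlorotriethylsilane, CC[Si](Cl)(CC)CC
Why: silyl ether formation at both hydroxyl groups, which avoids a free hydroxy aldehyde (lactol) in the next step.

Step 6
Reactants: 7 tris-silyl ether
Product: 8 (2E)-4-[(tert-butyldimethylsilyl)oxy]-3-methyl-2-{3-[(triethylsilyl)oxy]butyl}but-2-enal
Conditions: (COCl)2, DMSO, CH2Cl2, −78 → −40 °C; then Et3N
Reagents that add atoms: none
Why: Swern oxidation, under which a primary triethylsilyl ether is converted directly into the aldehyde while the secondary triethylsilyl ether and the tert-butyldimethylsilyl ether persist.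

Step 7
Reactants: 8 (2E)-enal; 9 cyclopentanone
Product: 12 (2E)-2-[(2E)-4-[(tert-butyldimethylsilyl)oxy]-3-methyl-2-{3-[(triethylsilyl)oxy]butyl}but-2-en-1-ylidene]cyclopentan-1-one, via lithium aldolate 10 (not isolated), via allylic mesylate 11 (not isolated)
Conditions: LiN(iPr)2, THF, −78 °C, 9; then 8; then MsCl, −78 → 0 °C; then DBU, rt
Reagents that add atoms: none
Why: aldol condensation run as directed aldol addition to the non-enolisable enal, O-mesylation of the aldolate and E1cB elimination, which should give the thermodynamically preferred (E)-alkylidene ketone.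

Step 8
Reactants: 12 dienone
Product: 13 (1S,2E)-2-[(2E)-4-[(tert-butyldimethylsilyl)oxy]-3-methyl-2-{3-[(triethylsilyl)oxy]butyl}but-2-en-1-ylidene]-1-(prop-2-en-1-yl)cyclopentan-1-ol
Conditions: Ti(OiPr)4 (30 mol %), (S)-BINOL (30 mol %), iPrOH (20 equiv), Sn(CH2CH=CH2)4 (1.5 equiv), CH2Cl2, rt
Reagents that add atoms: tetraallyltin, C=CC[Sn](CC=C)(CC=C)CC=C
Why: catalytic enantioselective 1,2-allylation of a ketone with the titanium–BINOL–isopropanol system, which accepts α-substituted cyclic enones and tells the sp2 α-carbon from the α′-methylene group; this sets the one stereocentre from which all others are relayed.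

Step 9
Reactants: 13 (1S)-carbinol
Product: 14 (1S,2E)-2-[(2E)-4-[(tert-butyldimethylsilyl)oxy]-2-(3-hydroxybutyl)-3-methylbut-2-en-1-ylidene]-1-(prop-2-en-1-yl)cyclopentan-1-ol
Conditions: HF·pyridine, pyridine, THF, 0 °C
Reagents that add atoms: none
Why: selective desilylation; buffered fluoride cleaves the secondary triethylsilyl ether much faster than the primary tert-butyldimethylsilyl ether, and the near-neutral medium should not ionise the tertiary dienyl carbinol.

Step 10
Reactants: 14 diol
Product: 15 (1S,2E)-2-[(2E)-4-[(tert-butyldimethylsilyl)oxy]-3-methyl-2-(3-oxobutyl)but-2-en-1-ylidene]-1-(prop-2-en-1-yl)cyclopentan-1-ol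
Conditions: Dess–Martin periodinane, NaHCO3, CH2Cl2, 0 °C → rt
Reagents that add atoms: none
Why: Dess–Martin oxidation of the secondary alcohol to the methyl ketone; the tertiary alcohol cannot be oxidised and the buffer protects it from acid.

Step 11
Reactants: 15 (1S)-1-allyl-2-alkylidenecyclopentanol methyl ketone
Product: 18 (5R,6S,9E,10R)-9-{1-[(tert-butyldimethylsilyl)oxy]propan-2-ylidene}-6-methyl-10-(prop-2-en-1-yl)-6-[(trimethylsilyl)oxy]spiro[4.5]decan-1-one, via potassium enolate 16 (not isolated), via potassium aldolate 17 (not isolated)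
Conditions: KN(SiMe3)2 (1.05 equiv), THF, −78 → 0 °C; then Me3SiCl, −78 °C → rt
Reagents that add atoms: chlorotrimethylsilane, C[Si](C)(C)Cl
Why: Proposed new method: the potassium alkoxide of 15 is a 3-oxido-1,5-diene and should undergo the anion-accelerated [3,3] sigmatropic shift (anionic oxy-Cope rearrangement, the closest known reaction type, here joined to the equally well-known intramolecular ketone–ketone aldol addition of a regiodefined enolate), which moves the allyl group from the carbinol carbon to the exocyclic alkene carbon and unveils the tetrasubstituted cyclopentanone enolate 16 beside the methyl ketone. The rearrangement closes no ring; the addition of the enolate α-carbon (the future spiro atom) to the methyl ketone closes the cyclohexane in a 6-(enolexo)-exo-trig mode and gives aldolate 17, which is silylated in the flask so that it cannot revert. The allyl-bearing centre follows from chirality transfer: the ring-fused diene can reach only one chair, with the oxygen axial and the (E)-alkenyl group equatorial, so the (S)-carbinol should deliver the allyl group to one face of the alkene and give the (R) centre. The spiro and tertiary carbinol centres are set in the aldol chair, in which A(1,3) strain against the methyl group of the tetrasubstituted exocyclic alkene forces the allyl group axial, the ketone methyl group takes the equatorial site to avoid it, and K+ bridging of the enolate and ketone oxygens places the cyclopentanone carbonyl gauche to the new C–O bond. The step needs chemoselectivity (rearrangement and ring closure faster than proton transfer from the enolisable methyl ketone and faster than loss of allylpotassium) and facial selectivity at the enolate; the first is served by the rearrangement itself delivering the enolate regiospecifically at the end of a six-atom tether, by one equivalent of base at low temperature and by silylation of the aldolate, the second by the conformational lock named above.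

Step 12
Reactants: 18 spiro ketone; 19 furan-2(5H)-one
Product: 22 (2S,5R,6S,9E,10R)-9-{1-[(tert-butyldimethylsilyl)oxy]propan-2-ylidene}-6-methyl-2-(5-oxo-2,5-dihydrofuran-3-yl)-10-(prop-2-en-1-yl)-6-[(trimethylsilyl)oxy]spiro[4.5]decan-1-one, via lithium lactone enolate 20 (not isolated), via phenylselanyl lactone 21 (not isolated)
Conditions: LiN(iPr)2, THF, −78 °C; 19, −78 °C; PhSeBr (1.0 equiv), −78 °C; then NaIO4, NaHCO3, THF/H2O, 0 °C → rt
Reagents that add atoms: none
Why: Michael addition of the only possible lithium enolate to the butenolide from the face opposite the silyloxy-bearing quaternary carbon should set the ring stereocentre trans to that carbon, and selenenylation of the resulting lactone enolate followed by selenoxide syn-elimination restores the butenolide double bond.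

Step 13
Reactants: 22 silyl ether
Product: 23 (2S,5R,6S,9E,10R)-9-{1-[(tert-butyldimethylsilyl)oxy]propan-2-ylidene}-6-hydroxy-6-methyl-2-(5-oxo-2,5-dihydrofuran-3-yl)-10-(prop-2-en-1-yl)spiro[4.5]decan-1-one
Conditions: pyridinium p-toluenesulfonate (cat.), MeOH, 0 °C
Reagents that add atoms: none
Why: acid-catalysed methanolysis removes the trimethylsilyl ether far faster than the primary tert-butyldimethylsilyl ether, and the non-basic medium keeps the acidic α-hydrogen next to the butenolide in place.

Step 14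
Reactants: 23 β-hydroxy ketone
Product: 24 4-[(1R,2S,5S,6S,9E,10R)-9-{1-[(tert-butyldimethylsilyl)oxy]propan-2-ylidene}-1,6-dihydroxy-6-methyl-10-(prop-2-en-1-yl)spiro[4.5]decan-2-yl]furan-2(5H)-one
Conditions: Me4NBH(OAc)3, MeCN/AcOH, −30 → 0 °C
Reagents that add atoms: none
Why: Evans–Saksena hydroxyl-directed reduction; the tertiary hydroxyl binds boron and delivers hydride to the ketone face on which it lies, which should give the secondary alcohol trans to the carbinol carbon on the spiro atom and cis to the butenolide.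

Step 15
Reactants: 24 diol
Product: 25 4-[(1R,2S,5S,6S,9E,10R)-9-{1-[(tert-butyldimethylsilyl)oxy]propan-2-ylidene}-1,6-dihydroxy-10-(3-hydroxypropyl)-6-methylspiro[4.5]decan-2-yl]furan-2(5H)-one
Conditions: 9-BBN-H (3.5 equiv), THF, 0 °C → rt; then aq. NaOAc, 30% H2O2, 0 °C
Reagents that add atoms: hydrogen peroxide, OO
Why: hydroboration–oxidation; 9-BBN-H adds anti-Markovnikov to the terminal alkene only, the electron-poor butenolide and the tetrasubstituted alkene do not react, and the buffered oxidation spares the lactone.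

Step 16
Reactants: 25 triol
Product: 26 4-[(1R,2S,5S,6S,9E,10R)-9-{1-[(tert-butyldimethylsilyl)oxy]propan-2-ylidene}-10-{3-[(tert-butyldimethylsilyl)oxy]propyl}-1,6-dihydroxy-6-methylspiro[4.5]decan-2-yl]furan-2(5H)-one
Conditions: tBuMe2SiCl (1.1 equiv), imidazole, CH2Cl2, 0 °C
Reagents that add atoms: tert-butylchlorodimethylsilane, CC(C)(C)[Si](C)(C)Cl
Why: silylation selective for the primary alcohol over the hindered secondary and the tertiary alcohol.

Step 17
Reactants: 26 butenolide
Product: 27 (1R,2S,5S,6S,9E,10R)-9-{1-[(tert-butyldimethylsilyl)oxy]propan-2-ylidene}-10-{3-[(tert-butyldimethylsilyl)oxy]propyl}-2-(5-hydroxy-2,5-dihydrofuran-3-yl)-6-methylspiro[4.5]decane-1,6-diol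
Conditions: iBu2AlH (3.5 equiv), CH2Cl2, −78 °C; aq. potassium sodium tartrate
Reagents that add atoms: none
Why: partial reduction of a lactone to the lactol; the aluminium hemiacetal is stable at −78 °C and the neutral work-up avoids dehydration to the furan.

Step 18
Reactants: 28 2-methylprop-2-en-1-ol; 29 1-bromo-3-methylbut-2-ene
Product: 30 6-methyl-2-methylidenehept-5-en-1-ol
Conditions: n-BuLi (2.2 equiv), TMEDA, Et2O/hexane, 0 °C → rt; then 29, −78 → 0 °C
Reagents that add atoms: none
Why: C-alkylation of the methallyl alcohol dianion by SN2 displacement of the primary allylic bromide.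

Step 19
Reactants: 30 6-methyl-2-methylidenehept-5-en-1-ol
Product: 31 2-(bromomethyl)-6-methylhepta-1,5-diene
Conditions: PBr3, pyridine (cat.), Et2O, 0 °C
Reagents that add atoms: phosphorus tribromide, BrP(Br)Br
Why: bromination of a primary allylic alcohol; allylic transposition is degenerate for this 2-substituted allyl system.

Step 20
Reactants: 31 2-(bromomethyl)-6-methylhepta-1,5-diene; 32 tributylphosphine
Product: 33 tributyl(6-methyl-2-methylidenehept-5-en-1-yl)phosphonium bromide
Conditions: MeCN, rt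
Reagents that add atoms: none
Why: quaternisation of the phosphine by SN2 at the allylic bromide.

Step 21
Reactants: 27 lactol; 33 phosphonium bromide
Product: 34 (1R,2S,5S,6S,9E,10R)-9-{1-[(tert-butyldimethylsilyl)oxy]propan-2-ylidene}-10-{3-[(tert-butyldimethylsilyl)oxy]propyl}-2-[(2Z,4E)-1-hydroxy-10-methyl-6-methylideneundeca-2,4,9-trien-2-yl]-6-methylspiro[4.5]decane-1,6-diol
Conditions: 33 (4.5 equiv), KOtBu (4.4 equiv), THF, 0 °C; then 27, −78 °C → rt
Reagents that add atoms: none
Why: Wittig olefination of the lactol through its open hydroxy enal form; allylic tributylphosphonium ylides should give the (E)-diene, and the Z geometry of the trisubstituted alkene is carried over from the butenolide ring.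

Step 22
Reactants: 34 triene triol
Product: 35 (2Z,4E)-2-[(1R,2S,5S,6S,9E,10R)-9-{1-[(tert-butyldimethylsilyl)oxy]propan-2-ylidene}-10-{3-[(tert-butyldimethylsilyl)oxy]propyl}-1,6-dihydroxy-6-methylspiro[4.5]decan-2-yl]-10-methyl-6-methylideneundeca-2,4,9-trien-1-yl acetate
Conditions: Ac2O (1.2 equiv), pyridine, CH2Cl2, 0 °C
Reagents that add atoms: acetic anhydride, CC(=O)OC(C)=O
Why: acylation selective for the primary allylic alcohol over the hindered secondary and the tertiary alcohol.

Step 23
Reactants: 35 acetate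
Product: 36 (2Z,4E)-2-[(1R,2S,5S,6S,9E,10R)-1,6-dihydroxy-9-(1-hydroxypropan-2-ylidene)-10-(3-hydroxypropyl)-6-methylspiro[4.5]decan-2-yl]-10-methyl-6-methylideneundeca-2,4,9-trien-1-yl acetate
Conditions: HF·pyridine, pyridine, THF, 0 °C → rt
Reagents that add atoms: none
Why: fluoride cleavage of both primary silyl ethers under buffered conditions that leave the allylic acetate and the triene alone.

Step 24
Reactants: 36 tetraol monoacetate
Product: 37 (2E)-2-[(1R,2S,5S,6S,10R)-2-[(2Z,4E)-1-acetoxy-10-methyl-6-methylideneundeca-2,4,9-trien-2-yl]-1,6-dihydroxy-10-(3-hydroxypropyl)-6-methylspiro[4.5]decan-9-ylidene]propanal (CNP0204268.1)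
Conditions: MnO2 (activated, excess), CH2Cl2, rt
Reagents that add atoms: none
Why: MnO2 oxidises only the allylic primary alcohol, under neutral conditions that keep the geometry of the tetrasubstituted enal.

**Compound list**

1 | rac-6-methyloxan-2-one (δ-hexalactone) | CC1CCCC(=O)O1 | starting material
2 | methyl 2-[(tert-butyldimethylsilyl)oxy]acetate | COC(=O)CO[Si](C)(C)C(C)(C)C | starting material
3 | 3-{2-[(tert-butyldimethylsilyl)oxy]acetyl}-6-methyloxan-2-one (stereoisomer mixture) | CC1CCC(C(=O)CO[Si](C)(C)C(C)(C)C)C(=O)O1 | intermediate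
4 | (1Z)-2-[(tert-butyldimethylsilyl)oxy]-1-(6-methyl-2-oxooxan-3-ylidene)ethyl trifluoromethanesulfonate | CC1CC/C(=C(/OS(=O)(=O)C(F)(F)F)CO[Si](C)(C)C(C)(C)C)C(=O)O1 | intermediate
5 | (3E)-3-{1-[(tert-butyldimethylsilyl)oxy]propan-2-ylidene}-6-methyloxan-2-one | CC1CC/C(=C(/C)CO[Si](C)(C)C(C)(C)C)C(=O)O1 | intermediate
6 | (2E)-2-{1-[(tert-butyldimethylsilyl)oxy]propan-2-ylidene}hexane-1,5-diol | CC(O)CC/C(CO)=C(/C)CO[Si](C)(C)C(C)(C)C | intermediate
7 | (2E)-1-[(tert-butyldimethylsilyl)oxy]-2-methyl-6-[(triethylsilyl)oxy]-3-{[(triethylsilyl)oxy]methyl}hept-2-ene | CC(O[Si](CC)(CC)CC)CC/C(CO[Si](CC)(CC)CC)=C(/C)CO[Si](C)(C)C(C)(C)C | intermediate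
8 | (2E)-4-[(tert-butyldimethylsilyl)oxy]-3-methyl-2-{3-[(triethylsilyl)oxy]butyl}but-2-enal | CC(O[Si](CC)(CC)CC)CC/C(C=O)=C(/C)CO[Si](C)(C)C(C)(C)C | intermediate
9 | cyclopentanone | O=C1CCCC1 | starting material
10 | lithium (2E)-4-[(tert-butyldimethylsilyl)oxy]-3-methyl-1-(2-oxocyclopentyl)-2-{3-[(triethylsilyl)oxy]butyl}but-2-en-1-olate (not isolated) | CC(O[Si](CC)(CC)CC)CC/C(=C(/C)CO[Si](C)(C)C(C)(C)C)C([O-])C1CCCC1=O.[Li+] | intermediate
11 | (2E)-4-[(tert-butyldimethylsilyl)oxy]-3-methyl-1-(2-oxocyclopentyl)-2-{3-[(triethylsilyl)oxy]butyl}but-2-en-1-yl methanesulfonate (not isolated) | CC(O[Si](CC)(CC)CC)CC/C(=C(/C)CO[Si](C)(C)C(C)(C)C)C(OS(C)(=O)=O)C1CCCC1=O | intermediate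
12 | (2E)-2-[(2E)-4-[(tert-butyldimethylsilyl)oxy]-3-methyl-2-{3-[(triethylsilyl)oxy]butyl}but-2-en-1-ylidene]cyclopentan-1-one | O=C1CCC/C1=C\C(CCC(C)O[Si](CC)(CC)CC)=C(/C)CO[Si](C)(C)C(C)(C)C | intermediate
13 | (1S,2E)-2-[(2E)-4-[(tert-butyldimethylsilyl)oxy]-3-methyl-2-{3-[(triethylsilyl)oxy]butyl}but-2-en-1-ylidene]-1-(prop-2-en-1-yl)cyclopentan-1-ol | O[C@]1(CC=C)CCC/C1=C\C(CCC(C)O[Si](CC)(CC)CC)=C(/C)CO[Si](C)(C)C(C)(C)C | intermediate
14 | (1S,2E)-2-[(2E)-4-[(tert-butyldimethylsilyl)oxy]-2-(3-hydroxybutyl)-3-methylbut-2-en-1-ylidene]-1-(prop-2-en-1-yl)cyclopentan-1-ol | O[C@]1(CC=C)CCC/C1=C\C(CCC(C)O)=C(/C)CO[Si](C)(C)C(C)(C)C | intermediate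
15 | (1S,2E)-2-[(2E)-4-[(tert-butyldimethylsilyl)oxy]-3-methyl-2-(3-oxobutyl)but-2-en-1-ylidene]-1-(prop-2-en-1-yl)cyclopentan-1-ol | O[C@]1(CC=C)CCC/C1=C\C(CCC(C)=O)=C(/C)CO[Si](C)(C)C(C)(C)C | intermediate
16 | potassium 2-{(1R)-1-[(2E)-1-[(tert-butyldimethylsilyl)oxy]-2-methyl-6-oxohept-2-en-3-yl]but-3-en-1-yl}cyclopent-1-en-1-olate (not isolated) | [K+].[O-]C1=C(CCC1)[C@H](CC=C)/C(CCC(C)=O)=C(\C)CO[Si](C)(C)C(C)(C)C | intermediate
17 | potassium (5R,6S,9E,10R)-9-{1-[(tert-butyldimethylsilyl)oxy]propan-2-ylidene}-6-methyl-1-oxo-10-(prop-2-en-1-yl)spiro[4.5]decan-6-olate (not isolated) | [K+].O=C1CCC[C@]12[C@H](CC=C)/C(=C(\C)CO[Si](C)(C)C(C)(C)C)CC[C@]2(C)[O-] | intermediate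
18 | (5R,6S,9E,10R)-9-{1-[(tert-butyldimethylsilyl)oxy]propan-2-ylidene}-6-methyl-10-(prop-2-en-1-yl)-6-[(trimethylsilyl)oxy]spiro[4.5]decan-1-one | O=C1CCC[C@]12[C@H](CC=C)/C(=C(\C)CO[Si](C)(C)C(C)(C)C)CC[C@]2(C)O[Si](C)(C)C | intermediate
19 | furan-2(5H)-one | O=C1C=CCO1 | starting material
20 | lithium 4,5-dihydrofuran-2-olate carrying the spiro ketone of 18 at its 4-position (Michael adduct enolate, not isolated) | [Li+].[O-]C1=CC(CO1)[C@@H]2CC[C@]3([C@H](CC=C)/C(=C(\C)CO[Si](C)(C)C(C)(C)C)CC[C@]3(C)O[Si](C)(C)C)C2=O | intermediate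
21 | spiro ketone of 18 carrying a 5-oxo-4-(phenylselanyl)oxolan-3-yl group at its α-carbon (not isolated) | O=C1OCC([C@@H]2CC[C@]3([C@H](CC=C)/C(=C(\C)CO[Si](C)(C)C(C)(C)C)CC[C@]3(C)O[Si](C)(C)C)C2=O)C1[Se]c1ccccc1 | intermediate
22 | (2S,5R,6S,9E,10R)-9-{1-[(tert-butyldimethylsilyl)oxy]propan-2-ylidene}-6-methyl-2-(5-oxo-2,5-dihydrofuran-3-yl)-10-(prop-2-en-1-yl)-6-[(trimethylsilyl)oxy]spiro[4.5]decan-1-one | O=C1C=C(CO1)[C@@H]2CC[C@]3([C@H](CC=C)/C(=C(\C)CO[Si](C)(C)C(C)(C)C)CC[C@]3(C)O[Si](C)(C)C)C2=O | intermediate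
23 | (2S,5R,6S,9E,10R)-9-{1-[(tert-butyldimethylsilyl)oxy]propan-2-ylidene}-6-hydroxy-6-methyl-2-(5-oxo-2,5-dihydrofuran-3-yl)-10-(prop-2-en-1-yl)spiro[4.5]decan-1-one | O=C1C=C(CO1)[C@@H]2CC[C@]3([C@H](CC=C)/C(=C(\C)CO[Si](C)(C)C(C)(C)C)CC[C@]3(C)O)C2=O | intermediate
24 | 4-[(1R,2S,5S,6S,9E,10R)-9-{1-[(tert-butyldimethylsilyl)oxy]propan-2-ylidene}-1,6-dihydroxy-6-methyl-10-(prop-2-en-1-yl)spiro[4.5]decan-2-yl]furan-2(5H)-one | O=C1C=C(CO1)[C@@H]2CC[C@]3([C@H](CC=C)/C(=C(\C)CO[Si](C)(C)C(C)(C)C)CC[C@]3(C)O)[C@@H]2O | intermediate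
25 | 4-[(1R,2S,5S,6S,9E,10R)-9-{1-[(tert-butyldimethylsilyl)oxy]propan-2-ylidene}-1,6-dihydroxy-10-(3-hydroxypropyl)-6-methylspiro[4.5]decan-2-yl]furan-2(5H)-one | O=C1C=C(CO1)[C@@H]2CC[C@]3([C@H](CCCO)/C(=C(\C)CO[Si](C)(C)C(C)(C)C)CC[C@]3(C)O)[C@@H]2O | intermediate
26 | 4-[(1R,2S,5S,6S,9E,10R)-9-{1-[(tert-butyldimethylsilyl)oxy]propan-2-ylidene}-10-{3-[(tert-butyldimethylsilyl)oxy]propyl}-1,6-dihydroxy-6-methylspiro[4.5]decan-2-yl]furan-2(5H)-one | O=C1C=C(CO1)[C@@H]2CC[C@]3([C@H](CCCO[Si](C)(C)C(C)(C)C)/C(=C(\C)CO[Si](C)(C)C(C)(C)C)CC[C@]3(C)O)[C@@H]2O | intermediate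
27 | (1R,2S,5S,6S,9E,10R)-9-{1-[(tert-butyldimethylsilyl)oxy]propan-2-ylidene}-10-{3-[(tert-butyldimethylsilyl)oxy]propyl}-2-(5-hydroxy-2,5-dihydrofuran-3-yl)-6-methylspiro[4.5]decane-1,6-diol (anomer mixture) | OC1C=C(CO1)[C@@H]2CC[C@]3([C@H](CCCO[Si](C)(C)C(C)(C)C)/C(=C(\C)CO[Si](C)(C)C(C)(C)C)CC[C@]3(C)O)[C@@H]2O | intermediate
28 | 2-methylprop-2-en-1-ol | C=C(C)CO | starting material
29 | 1-bromo-3-methylbut-2-ene | CC(C)=CCBr | starting material
30 | 6-methyl-2-methylidenehept-5-en-1-ol | C=C(CO)CCC=C(C)C | intermediate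
31 | 2-(bromomethyl)-6-methylhepta-1,5-diene | C=C(CBr)CCC=C(C)C | intermediate
32 | tributylphosphine | CCCCP(CCCC)CCCC | starting material
33 | tributyl(6-methyl-2-methylidenehept-5-en-1-yl)phosphonium bromide | [Br-].CCCC[P+](CCCC)(CCCC)CC(=C)CCC=C(C)C | intermediate
34 | (1R,2S,5S,6S,9E,10R)-9-{1-[(tert-butyldimethylsilyl)oxy]propan-2-ylidene}-10-{3-[(tert-butyldimethylsilyl)oxy]propyl}-2-[(2Z,4E)-1-hydroxy-10-methyl-6-methylideneundeca-2,4,9-trien-2-yl]-6-methylspiro[4.5]decane-1,6-diol | C=C(/C=C/C=C(\CO)[C@@H]1CC[C@]2([C@H](CCCO[Si](C)(C)C(C)(C)C)/C(=C(\C)CO[Si](C)(C)C(C)(C)C)CC[C@]2(C)O)[C@@H]1O)CCC=C(C)C | intermediate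
35 | primary allylic acetate of 34 | C=C(/C=C/C=C(\COC(C)=O)[C@@H]1CC[C@]2([C@H](CCCO[Si](C)(C)C(C)(C)C)/C(=C(\C)CO[Si](C)(C)C(C)(C)C)CC[C@]2(C)O)[C@@H]1O)CCC=C(C)C | intermediate
36 | (2Z,4E)-2-[(1R,2S,5S,6S,9E,10R)-1,6-dihydroxy-9-(1-hydroxypropan-2-ylidene)-10-(3-hydroxypropyl)-6-methylspiro[4.5]decan-2-yl]-10-methyl-6-methylideneundeca-2,4,9-trien-1-yl acetate | C=C(/C=C/C=C(\COC(C)=O)[C@@H]1CC[C@]2([C@H](CCCO)/C(=C(\C)CO)CC[C@]2(C)O)[C@@H]1O)CCC=C(C)C | intermediate
37 | CNP0204268.1, (2E)-2-[(1R,2S,5S,6S,10R)-2-[(2Z,4E)-1-acetoxy-10-methyl-6-methylideneundeca-2,4,9-trien-2-yl]-1,6-dihydroxy-10-(3-hydroxypropyl)-6-methylspiro[4.5]decan-9-ylidene]propanal | C=C(/C=C/C=C(\COC(C)=O)[C@@H]1CC[C@]2([C@H](CCCO)/C(=C(\C)C=O)CC[C@]2(C)O)[C@@H]1O)CCC=C(C)C | target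

**Step count and risks**

Total step count: 24. Longest linear sequence: 21 steps (steps 1–17 and 21–24, from δ-hexalactone); steps 18–20 make the phosphonium salt.

Steps most likely to fail:

1. Step 11 (proposed new method). What may go wrong: proton transfer from the enolisable methyl ketone to the alkoxide or to the rearranged enolate before ring closure, which would scramble the enolate position and open an aldol path onto the cyclopentanone carbonyl; and reversible aldol addition with loss of facial control. Fallback: rearrangement and ring closure are separated and the enolate is regenerated reductively. The fallback sets out from 13, in which the methyl ketone is still masked. KN(SiMe3)2 and 18-crown-6 in THF should effect the anionic oxy-Cope rearrangement alone, and quenching the enolate with N-bromosuccinimide should give the α-bromo ketone F1. Buffered HF·pyridine then gives the bromo keto alcohol F2, and Dess–Martin oxidation the bromo diketone F3. SmI2 in THF at −78 °C should form the samarium enolate only at the brominated carbon and close the ring by a chelation-controlled Reformatsky-type aldol addition to give the spiro ketol F4. 1-(Trimethylsilyl)imidazole converts this into 18, where the route is rejoined.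

2. Step 12. What may go wrong: proton transfer from the γ-position of the furanone to the basic lithium enolate in place of conjugate addition, and insufficient facial discrimination at the enolate carbon. Fallback: the conjugate addition is run on a silyl enol ether under Lewis acid catalysis, with no basic enolate present. The fallback sets out from 18, which LiN(iPr)2 and Me3SiCl convert into the trimethylsilyl enol ether F5. Mukaiyama–Michael addition of this to 19 (Me3SiOTf cat., CH2Cl2, −78 °C) should give the silyl ketene acetal F6, and PhSeCl converts that into 21. The route is rejoined at 21, which is oxidised to 22 as in step 12.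

3. Step 21. What may go wrong: erosion of E selectivity in the addition of the semi-stabilised ylide, and base-induced Z to E isomerisation of the ring-opened hydroxy enal. Fallback: the diene is made by cross-coupling. The fallback sets out from 27; Takai–Utimoto olefination (CrCl2, Cl2CHB(pin), LiI, THF) should give the (E)-alkenyl boronate F7 under non-basic conditions. The coupling partner, the enol triflate F8, is made from commercial 6-methylhept-5-en-2-one (LiN(iPr)2, THF, −78 °C; PhNTf2). Suzuki–Miyaura coupling of the two (Pd(PPh3)4, aq. K3PO4, THF) should give 34, where the route is rejoined.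

**Further compounds**

F1 | step 11 | 2-bromo-2-{(1R)-1-[(2E)-1-[(tert-butyldimethylsilyl)oxy]-2-methyl-6-[(triethylsilyl)oxy]hept-2-en-3-yl]but-3-en-1-yl}cyclopentan-1-one | O=C1CCCC1(Br)[C@H](CC=C)/C(CCC(C)O[Si](CC)(CC)CC)=C(\C)CO[Si](C)(C)C(C)(C)C
F2 | step 11 | 2-bromo-2-{(1R)-1-[(2E)-1-[(tert-butyldimethylsilyl)oxy]-6-hydroxy-2-methylhept-2-en-3-yl]but-3-en-1-yl}cyclopentan-1-one | O=C1CCCC1(Br)[C@H](CC=C)/C(CCC(C)O)=C(\C)CO[Si](C)(C)C(C)(C)C
F3 | step 11 | 2-bromo-2-{(1R)-1-[(2E)-1-[(tert-butyldimethylsilyl)oxy]-2-methyl-6-oxohept-2-en-3-yl]but-3-en-1-yl}cyclopentan-1-one | O=C1CCCC1(Br)[C@H](CC=C)/C(CCC(C)=O)=C(\C)CO[Si](C)(C)C(C)(C)C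
F4 | step 11 | (5R,6S,9E,10R)-9-{1-[(tert-butyldimethylsilyl)oxy]propan-2-ylidene}-6-hydroxy-6-methyl-10-(prop-2-en-1-yl)spiro[4.5]decan-1-one | O=C1CCC[C@]12[C@H](CC=C)/C(=C(\C)CO[Si](C)(C)C(C)(C)C)CC[C@]2(C)O
F5 | step 12 | trimethylsilyl enol ether of 18 (spiro[4.5]dec-1-ene with the silyloxy group on the alkene carbon next to the spiro atom) | C[Si](C)(C)OC1=CCC[C@]12[C@H](CC=C)/C(=C(\C)CO[Si](C)(C)C(C)(C)C)CC[C@]2(C)O[Si](C)(C)C
F6 | step 12 | spiro ketone of 18 carrying a 5-[(trimethylsilyl)oxy]-2,3-dihydrofuran-3-yl group at its α-carbon | C[Si](C)(C)OC1=CC(CO1)[C@@H]2CC[C@]3([C@H](CC=C)/C(=C(\C)CO[Si](C)(C)C(C)(C)C)CC[C@]3(C)O[Si](C)(C)C)C2=O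
F7 | step 21 | (1R,2S,5S,6S,9E,10R)-9-{1-[(tert-butyldimethylsilyl)oxy]propan-2-ylidene}-10-{3-[(tert-butyldimethylsilyl)oxy]propyl}-2-[(2Z,4E)-1-hydroxy-5-(4,4,5,5-tetramethyl-1,3,2-dioxaborolan-2-yl)penta-2,4-dien-2-yl]-6-methylspiro[4.5]decane-1,6-diol | CC1(C)OB(OC1(C)C)/C=C/C=C(\CO)[C@@H]2CC[C@]3([C@H](CCCO[Si](C)(C)C(C)(C)C)/C(=C(\C)CO[Si](C)(C)C(C)(C)C)CC[C@]3(C)O)[C@@H]2O
F8 | step 21 | 6-methylhepta-1,5-dien-2-yl trifluoromethanesulfonate | C=C(OS(=O)(=O)C(F)(F)F)CCC=C(C)C
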